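## Analysis of the target

Naamine C is a fully substituted 2-aminoimidazole (ring A: N1, C2, N3, C4, C5). N1 carries a methyl group, C2 a free amino group, C4 a 4-methoxybenzyl group (ring B) and C5 a 2-hydroxy-3,4-dimethoxybenzyl group (ring C, C1'–C6'). The molecule has no stereocentre, no stereogenic double bond and no axis, so it is achiral and the synthetic problem is purely one of constitution. The difficulty is regiochemical: two similar benzyl groups must be placed on C4 and C5, and the more hindered, phenolic one must end up next to the N-methyl nitrogen and not next to N3. The sensitive parts are the electron-rich, basic and easily oxidised 2-aminoimidazole, the free phenol, and two doubly activated methylene groups. The feature that the route exploits is the hydroxyl group on C2' of ring C, which sits ortho to C1', the carbon that bears the methylene bound to C5 of ring A. This o-hydroxybenzyl unit is the formal adduct of an o-quinone methide and a nucleophilic carbon. C5 is such a carbon: it is the β-carbon of the N1–C5=C4 enamine and is further activated by the C2 amino group.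

## Retrosynthetic reasoning

**Disconnection 1, C5–CH2 bond between ring A and ring C (key step).** Target 15 is cut into the C5-unsubstituted aminoimidazole 11 and the o-quinone methide 14, which is released in the flask from the o-hydroxybenzyl alcohol 13. The cut is made here because the ortho phenol makes the benzylic carbon an electrophile without any activating or protecting group. It removes half of the mass in one operation and leaves only one ring carbon of 11 with a hydrogen, so the regiochemistry on ring A is decided before the key step. The forward reaction must favour C- over N-alkylation and stop after one benzyl group. A description of this step, the alkylation of 11 by 14, is not the route usually drawn first, which builds both benzyl groups into an acyclic precursor before the ring is closed.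

**Disconnection 2, benzylic C–O of 13.** Alcohol 13 goes back to aldehyde 12 by a hydride reduction. The formyl carbon of 12 already fixes the position of the new bond on ring C, so no regiochemical question arises on the arene.

**Disconnection 3, ring A of 11 (N3–C4 and N1–C2).** The aminoimidazole 11 is cut into the α-(methylamino) ketone salt 8 and cyanamide 9, by way of the ketoguanidine 10. The methyl group sits on the amine nitrogen, so this nitrogen must become N1 and its methylene must become C5–H; the ketone carbon with its 4-methoxybenzyl group becomes C4. The placement of N-methyl relative to the free C5 position is therefore intrinsic.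

**Disconnection 4, C(=O)–CH2Ar bond of 8.** Salt 8 comes from the carbamate 7 by loss of the tert-butoxycarbonyl group. Ketone 7 is cut at the acyl–benzyl bond into the N-methoxy-N-methyl amide 4 and the benzylic Grignard reagent 5; the chelated adduct 6 guards against double addition.

**Disconnection 5, amide bond of 4.** Amide 4 is made from the protected amino acid 1 and the hydroxylamine salt 2 through the acyl imidazolide 3.

## Alternatives that were turned down

**Alternative 1:** the textbook disconnection closes ring A last, from an acyclic α-amino ketone that already carries both benzyl groups. The N-methoxy-N-methyl amide A1 of an N-protected, N-methylated, O-benzylated 2-hydroxy-3,4-dimethoxyphenylalanine would be treated with Grignard reagent 5; after deprotection the amino ketone A2 would be condensed with cyanamide 9 and debenzylated. The ring closure is reliable. It was turned down because the amino acid behind A1 is not commercial and costs four to five steps from aldehyde 12, the phenol needs a protecting group throughout, and a stereocentre is built only to be destroyed on aromatisation. The route would run to nine or ten linear steps for a bond set that the chosen key step reaches with unprotected partners.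

**Alternative 2:** ring A is closed by a 5-exo-dig hydroamination of a propargylguanidine, followed by exo-to-endo double-bond migration. A three-component alkyne–aldehyde–amine coupling of the homologated aldehyde A3, the aryl alkyne A4 and a methylamine bearing a removable group would give a propargylamine. N-deprotection and guanylation would give the propargylguanidine A5, whose cyclisation places ring B on the C4 methylene and ring C on the C5 methylene with correct regiochemistry. It is an attractive ring construction. It was turned down because A3 needs phenol protection and a one-carbon homologation of 12 and is an enolisable arylacetaldehyde that is awkward in the coupling. The sequence also carries an N-deprotection, a guanylation and a final debenzylation, eight to nine steps in all, and the 5-exo against 6-endo selectivity would have to be controlled as well.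

**Alternative 3:** both benzyl groups are put onto a preformed simple imidazole by sequential metalation. Stepwise halogen–metal exchange on a 1-methylimidazole dihalogenated at C4 and C5, addition to the two aryl aldehydes and deoxygenation of each carbinol would give the 2-unsubstituted imidazole A6; C2 metalation, azide transfer, reduction and debenzylation would complete the target. It was turned down because each benzyl group costs two steps, the amino group costs two more and needs an azide, and the phenol must be protected. The route is strictly linear with ten or more steps and fixes regiochemistry only through the order of the metalations.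

Key step: step 6

Remark on the chemistry (assumptions): the target is achiral, so the request for a single enantiomer needs no stereocontrol. (4-Methoxybenzyl)magnesium chloride 5 is taken as a commercial THF solution.

## Route

**Step 1**
Reactants: 1 N-(tert-butoxycarbonyl)sarcosine; 2 N,O-dimethylhydroxylamine hydrochloride
Product: 4 tert-butyl N-{2-[methoxy(methyl)amino]-2-oxoethyl}-N-methylcarbamate, via acyl imidazolide 3 (not isolated)
Conditions: CDI, CH2Cl2, 0 °C to rt; then 2, rt
Reagents that add atoms: 1,1'-carbonyldiimidazole (CDI), O=C(n1ccnc1)n1ccnc1 (supplies the imidazolyl group of intermediate 3 only; no atom of it remains in 4)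
Why: Standard amide formation through an acyl imidazolide; the imidazole set free takes up the hydrogen chloride of 2, and the tertiary carbamate has no N–H that could interfere.

**Step 2**
Reactants: 4 tert-butyl N-{2-[methoxy(methyl)amino]-2-oxoethyl}-N-methylcarbamate; 5 (4-methoxybenzyl)magnesium chloride
Product: 7 tert-butyl N-[3-(4-methoxyphenyl)-2-oxopropyl]-N-methylcarbamate, via chelated tetrahedral magnesium adduct 6 (not isolated)
Conditions: 5 (0.25 M in THF, 1.4 equiv), THF, −20 to 0 °C; then cold 1 M HCl
Reagents that add atoms: none
Why: Weinreb ketone synthesis; the five-membered magnesium chelate 6 should persist until the quench, so the ketone is not exposed to the Grignard reagent, and the carbamate carries no acidic N–H.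

**Step 3**
Reactants: 7 tert-butyl N-[3-(4-methoxyphenyl)-2-oxopropyl]-N-methylcarbamate
Product: 8 1-(4-methoxyphenyl)-3-(methylamino)propan-2-one hydrochloride
Conditions: 4 M HCl in 1,4-dioxane, rt; evaporation
Reagents that add atoms: hydrogen chloride, Cl
Why: Acidolysis of the tert-butyl carbamate; the α-amino ketone is kept as its hydrochloride, which blocks self-condensation of the free base.

**Step 4**
Reactants: 8 1-(4-methoxyphenyl)-3-(methylamino)propan-2-one hydrochloride; 9 cyanamide
Product: 11 4-[(4-methoxyphenyl)methyl]-1-methyl-1H-imidazol-2-amine, via ketoguanidine hydrochloride 10 (not isolated)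
Conditions: H2NCN (50% aq., 3 equiv), H2O–EtOH, pH 4.5, 95 °C; then aq. NaOH to pH 12, extraction under Ar
Reagents that add atoms: none
Why: Cyanamide cyclocondensation of an α-amino ketone (Marckwald-type 2-aminoimidazole synthesis): the secondary amine adds to the nitrile to give 10, and a guanidine NH2 then condenses with the ketone and the ring aromatises by dehydration. Because the methyl group is on the amine nitrogen, only the 1-methyl-4-benzyl isomer with a free C5–H can form.

**Step 5**
Reactants: 12 2-hydroxy-3,4-dimethoxybenzaldehyde
Product: 13 6-(hydroxymethyl)-2,3-dimethoxyphenol
Conditions: NaBH4, MeOH, 0 °C; pH 7 phosphate buffer; concentration below 30 °C, used at once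
Reagents that add atoms: none
Why: Borohydride reduction of an aryl aldehyde; neutral, cold work-up avoids premature ionisation of the very electron-rich o-hydroxybenzyl alcohol.

**Step 6**
Reactants: 11 4-[(4-methoxyphenyl)methyl]-1-methyl-1H-imidazol-2-amine; 13 6-(hydroxymethyl)-2,3-dimethoxyphenol
Product: 15 naamine C, via o-quinone methide 14 (not isolated)
Conditions: 11 (1.5 equiv), AcOH (0.5 equiv), degassed H2O–MeCN 2:1, 90 °C, Ar; 13 added over 2 h by syringe pump
Reagents that add atoms: none
Why: Proposed new method: C5–H benzylation of a 2-aminoimidazole by an o-quinone methide has not been shown on this substrate class; the closest known reaction types are the conjugate (Friedel–Crafts-type) addition of indoles, pyrroles and enaminones to o-quinone methides released from o-hydroxybenzyl alcohols or phenolic Mannich bases, and the C4/C5 hydroxyalkylation and Mannich-type reactions of 2-aminoimidazoles with aldehydes and iminium ions. Mechanism: in the hot, weakly basic protic medium 13 should undergo 1,4-elimination of water, helped by the C4' methoxy group para to the benzylic carbon, to give 14; C5 of 11, the β-carbon of the N1–C5=C4 enamine that is further fed by the C2 amino group, adds to the exocyclic methylene; the phenoxide/5H-imidazolium (guanidinium-type) zwitterion then loses the C5 proton, so that both rings are aromatic again. No ring is closed and no stereocentre is formed. Selectivity 1, site on ring A: C5 is the only ring carbon that carries hydrogen, and an ipso attack at C4 cannot rearomatise and should revert. Selectivity 2, C against N: adducts at N3 or at the exocyclic nitrogen are phenolic Mannich bases with an amidine-type leaving group and should return to 14 at 90 °C, whereas the C-adduct is irreversible, so the material is funnelled to 15 under thermodynamic control. Selectivity 3, one benzyl group and no self-condensation of 14 with phenol rings: slow addition keeps 14 dilute, 11 is in excess and is by far the best π-nucleophile present, and the half-neutralised aminoimidazole buffer (pH near 8.5) keeps the phenols largely un-ionised. The position of the new bond on ring C is fixed beforehand by the formyl carbon of 12.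

## Compound list

1 | N-(tert-butoxycarbonyl)sarcosine | CN(CC(=O)O)C(=O)OC(C)(C)C | starting material
2 | N,O-dimethylhydroxylamine hydrochloride | CNOC.Cl | starting material
3 | tert-butyl N-[2-(1H-imidazol-1-yl)-2-oxoethyl]-N-methylcarbamate (acyl imidazolide, not isolated) | CN(CC(=O)n1ccnc1)C(=O)OC(C)(C)C | intermediate
4 | tert-butyl N-{2-[methoxy(methyl)amino]-2-oxoethyl}-N-methylcarbamate | CON(C)C(=O)CN(C)C(=O)OC(C)(C)C | intermediate
5 | (4-methoxybenzyl)magnesium chloride | COc1ccc(C[Mg]Cl)cc1 | starting material
6 | chelated tetrahedral chloromagnesium adduct of 4 and 5 (not isolated) | COc1ccc(CC(O[Mg]Cl)(CN(C)C(=O)OC(C)(C)C)N(C)OC)cc1 | intermediate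
7 | tert-butyl N-[3-(4-methoxyphenyl)-2-oxopropyl]-N-methylcarbamate | COc1ccc(CC(=O)CN(C)C(=O)OC(C)(C)C)cc1 | intermediate
8 | 1-(4-methoxyphenyl)-3-(methylamino)propan-2-one hydrochloride | CNCC(=O)Cc1ccc(OC)cc1.Cl | intermediate
9 | cyanamide | NC#N | starting material
10 | 1-[3-(4-methoxyphenyl)-2-oxopropyl]-1-methylguanidine hydrochloride (not isolated) | COc1ccc(CC(=O)CN(C)C(N)=N)cc1.Cl | intermediate
11 | 4-[(4-methoxyphenyl)methyl]-1-methyl-1H-imidazol-2-amine | COc1ccc(Cc2cn(C)c(N)n2)cc1 | intermediate
12 | 2-hydroxy-3,4-dimethoxybenzaldehyde | COc1ccc(C=O)c(O)c1OC | starting material
13 | 6-(hydroxymethyl)-2,3-dimethoxyphenol | COc1ccc(CO)c(O)c1OC | intermediate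
14 | 2,3-dimethoxy-6-methylidenecyclohexa-2,4-dien-1-one (o-quinone methide, not isolated) | C=C1C=CC(OC)=C(OC)C1=O | intermediate
15 | naamine C, 6-({2-amino-5-[(4-methoxyphenyl)methyl]-3-methyl-3H-imidazol-4-yl}methyl)-2,3-dimethoxyphenol | COc1ccc(Cc2nc(N)n(C)c2Cc2ccc(OC)c(OC)c2O)cc1 | target

## Step count and risk

Total: 6 steps. Longest linear sequence: 5 steps (steps 1, 2, 3, 4 and 6); step 5 is a one-step side branch.

**Step 6 (key step, proposed new method).** What may go wrong: alkylation at nitrogen that fails to revert, self-condensation of the quinone methide with phenolic rings into diarylmethane oligomers, and oxidative degradation of the aminoimidazole at 90 °C. The fallback uses known chemistry and inverts the polarity at C5; it sets out from 11 and 12 and comes back to the route at 15. Amine 11 is heated with N,N-dimethylformamide dimethyl acetal in toluene to give the N,N-dimethylformamidine F1. Iodination with N-iodosuccinimide in MeCN at 0 °C in the dark should give the 5-iodoimidazole F2. Iodine–magnesium exchange with iPrMgCl·LiCl in THF at −20 °C and addition of the heteroaryl Grignard reagent to the sodium phenoxide of 12 (pre-formed with NaH in THF) should give the racemic carbinol F3. Ionic deoxygenation with Et3SiH and TFA in CH2Cl2 should give the benzylated formamidine F4, and hydrolysis of the formamidine with aqueous HCl in EtOH at 70 °C should release 15.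

**Step 4.** What may go wrong: slow guanylation of the hindered secondary ammonium ion, so that oligomerisation of cyanamide and aldol-type self-condensation of the benzylic ketone take over during long heating. The fallback separates guanylation from ring closure; it sets out from 8 and comes back at 11. Salt 8 is treated with N,N'-di-Boc-1H-pyrazole-1-carboxamidine and iPr2NEt in MeCN at rt to give the di-Boc ketoguanidine F5. TFA in CH2Cl2 followed by gentle warming removes both carbamates and should bring about cyclodehydration; basic work-up gives 11.

**Step 2.** What may go wrong: Wurtz-type homocoupling and low titre of the benzylic Grignard reagent, and competing deprotonation of the amide α-methylene, so that conversion stalls. The fallback forms the same C–C bond by enolate acylation and decarboxylation; it sets out from 3 (made from 1 as in step 1) and comes back at 7. The dianion of 4-methoxyphenylacetic acid (2 equiv iPrMgCl, THF, 0 °C) is acylated by imidazolide 3 to give the racemic β-keto acid F6, which should lose carbon dioxide on acidic work-up and gentle warming to give 7.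

**Step 5.** What may go wrong: premature ionisation of the product during work-up or concentration, followed by self-condensation. The fallback changes the quinone methide precursor to a bench-stable one; it sets out from 12 and comes back to the route at 14 within step 6. Reductive amination of 12 with dimethylamine and NaBH(OAc)3 in 1,2-dichloroethane gives the phenolic Mannich base F7. Heated with 11 in dioxane at 100–110 °C under Ar, it should expel the volatile amine and release 14, which is trapped to give 15.

## Further compounds

F1 | step 6 | N'-{4-[(4-methoxyphenyl)methyl]-1-methyl-1H-imidazol-2-yl}-N,N-dimethylmethanimidamide | COc1ccc(Cc2cn(C)c(/N=C/N(C)C)n2)cc1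
F2 | step 6 | N'-{5-iodo-4-[(4-methoxyphenyl)methyl]-1-methyl-1H-imidazol-2-yl}-N,N-dimethylmethanimidamide | COc1ccc(Cc2nc(/N=C/N(C)C)n(C)c2I)cc1
F3 | step 6 | N'-{5-[hydroxy(2-hydroxy-3,4-dimethoxyphenyl)methyl]-4-[(4-methoxyphenyl)methyl]-1-methyl-1H-imidazol-2-yl}-N,N-dimethylmethanimidamide (racemic) | COc1ccc(Cc2nc(/N=C/N(C)C)n(C)c2C(O)c2ccc(OC)c(OC)c2O)cc1
F4 | step 6 | N'-{5-[(2-hydroxy-3,4-dimethoxyphenyl)methyl]-4-[(4-methoxyphenyl)methyl]-1-methyl-1H-imidazol-2-yl}-N,N-dimethylmethanimidamide | COc1ccc(Cc2nc(/N=C/N(C)C)n(C)c2Cc2ccc(OC)c(OC)c2O)cc1
F5 | step 4 | N,N'-bis(tert-butoxycarbonyl)-N''-[3-(4-methoxyphenyl)-2-oxopropyl]-N''-methylguanidine | COc1ccc(CC(=O)CN(C)C(=NC(=O)OC(C)(C)C)NC(=O)OC(C)(C)C)cc1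
F6 | step 2 | 4-[(tert-butoxycarbonyl)(methyl)amino]-2-(4-methoxyphenyl)-3-oxobutanoic acid (racemic) | COc1ccc(C(C(=O)O)C(=O)CN(C)C(=O)OC(C)(C)C)cc1
F7 | step 5 | 6-[(dimethylamino)methyl]-2,3-dimethoxyphenol | CN(C)Cc1ccc(OC)c(OC)c1O
A1 | alternative 1 | tert-butyl N-{3-[2-(benzyloxy)-3,4-dimethoxyphenyl]-1-[methoxy(methyl)amino]-1-oxopropan-2-yl}-N-methylcarbamate (racemic) | CON(C)C(=O)C(Cc1ccc(OC)c(OC)c1OCc1ccccc1)N(C)C(=O)OC(C)(C)C
A2 | alternative 1 | 4-[2-(benzyloxy)-3,4-dimethoxyphenyl]-1-(4-methoxyphenyl)-3-(methylamino)butan-2-one (racemic) | COc1ccc(CC(=O)C(Cc2ccc(OC)c(OC)c2OCc2ccccc2)NC)cc1
A3 | alternative 2 | 2-[2-(benzyloxy)-3,4-dimethoxyphenyl]acetaldehyde | COc1ccc(CC=O)c(OCc2ccccc2)c1OC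
A4 | alternative 2 | 1-ethynyl-4-methoxybenzene | C#Cc1ccc(OC)cc1
A5 | alternative 2 | 1-{1-[2-(benzyloxy)-3,4-dimethoxyphenyl]-4-(4-methoxyphenyl)but-3-yn-2-yl}-1-methylguanidine (racemic) | COc1ccc(C#CC(Cc2ccc(OC)c(OC)c2OCc2ccccc2)N(C)C(N)=N)cc1
A6 | alternative 3 | 5-{[2-(benzyloxy)-3,4-dimethoxyphenyl]methyl}-4-[(4-methoxyphenyl)methyl]-1-methyl-1H-imidazole | COc1ccc(Cc2ncn(C)c2Cc2ccc(OC)c(OC)c2OCc2ccccc2)cc1
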